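Readings and results are simulated for an exercise; the scatter is artificial.

In a one-step world substrate becomes target and stays there, so yield y (target and product in the second phase together) follows conversion, but the earlier runs show something else.

| flask | substrate | reagent in the second phase | remark | time | volume of the second phase over the first |
|---|---|---|---|---|---|
| spring | 0.15 M | 0.121 M | run made earlier |  |  |
| summer | 0.24 M | 0.121 M | run made earlier |  |  |
| flask | 0.11 M | 0.121 M |  | 2.0 min | 1.0 |

| run | time / s | target / % | substrate / % |
|---|---|---|---|
| spring | 15.0 | 35 | 42 |
| spring | 30.0 | 38 | 24 |
| spring | 50.0 | 34 | 15 |
| spring | 60.0 | 30 | 9 |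
| spring | 80.0 | 27 | 5 |
| spring | 90.0 | 22 | 5 |
| spring | 120 | 18 | 2 |
| summer | 10.0 | 22 | 60 |
| summer | 20.0 | 29 | 44 |
| summer | 30.0 | 34 | 31 |
| summer | 50.0 | 25 | 18 |
| summer | 80.0 | 19 | 8 |
| summer | 90.0 | 17 | 11 |
| summer | 120 | 12 | 6 |

(scatter of a reading: 1.5 percentage points)

- amounts and yields of target count product in the second phase too
- in the second phase: reagent in the second phase, product in the second phase; everything else is in the first
- charges count per volume of the first phase; a concentration in a rate is the amount of a species over the volume of its own phase; every rate counts per litre of the first phase
- the numbers in the tables scatter with a standard deviation of 1.5 percentage points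
- the earlier runs hold the two phases in the same ratio of volumes as the flask asked about
- what has gone from substrate into another species counts as reacted, even if it can come back

- target and product in the second phase together at 2.0 min, in percent of the substrate charged
- part of the substrate charged that has reacted at 2.0 min

In the spring run target falls from 38 % at 30.0 s to 18 % at 120 s. I read that as an apparent fading constant of target, the logarithm of that ratio over that interval, k_f = 0.498 /min, with the feed from remaining substrate folded in. Stretching the line through the spring and summer readings at 30.0 s to the flask's charge gives 39.8 % at that time, and fading this by k_f up to 2.0 min gives my own estimate for the flask, y = 18.8 %.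

The forecast says y = 98 % and conversion 98 %, holding that “Substrate lost must therefore be target or its second-phase form”.

The flask gives y = 19.6 % and conversion 98.2 %.

    reagent in the reaction phase ⇌ reagent in the second phase, rate k1*([reagent in the reaction phase] - [reagent in the second phase]/K1) per volume of the first phase (partition coefficient = 0.920, kL = 0.390 /s)
    substrate + reagent in the reaction phase → target (k = 0.960 /M/s)
    target ⇌ product in the second phase, rate k3*([target] - [product in the second phase]/K3) per volume of the first phase (partition coefficient = 20.0, kL = 0.00380 /s)
    target → decomposed product (k = 0.0170 /s)
    reagent in the reaction phase → decomposed reagent (k = 0.00480 /s)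
    substrate ⇌ dormant form (K = 13.0, k = 0.0180 /s)

Part of the gap between conversion and yield in this flask comes from target decomposing while its passage into product in the second phase lags: this flask gives 66.7 % without that decomposition and 60.7 % without that bottleneck, and at 2.0 min decomposed product holds 47.1 % of the substrate charged, while dormant form, which counts as reacted, holds 31.5 %. From 39.8 % at 0.500 min to 19.6 % at 2.0 min, the flask fades at 0.472 /min, against k_f = 0.498 /min. Carried to the same flask read at 8.0 min, k_f gives 0.950 %, yet that flask holds 12.8 %, with 12.2 % as product in the second phase.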